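**Strategy**

Ring A (the p-menthane ring: C1 carbinol, C2 bonded to ring B, C4 isopropenyl) is cut at C3–C4 and C5–C6 into a 2-silyloxy-3-arylbutadiene and methyl vinyl ketone. The plan exploits the 1,4-relationship between oxygen-bearing C1 and side-chain-bearing C4 of ring A, with the future ring B on C2: one catalytic enantioselective Diels–Alder reaction closes ring A, sets C4 and leaves C1 as a masked ketone. Its precursor is a triisopropylsilyl enol ether diene carrying a tris(methoxymethyl)-protected phloroglucinol ring. C2 and C1 follow by equilibration and methyl addition; ring B is completed by directed lithiation–acylation, deprotection and dearomative double prenylation.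

Key step: step 5

Remark (numbering): ring A is numbered as in p-menthane throughout (C1 carbinol carbon, C2 aryl-bearing, C4 isopropenyl-bearing); ring B is the phloroglucinol-derived ring.
Remark (sense of induction in step 5): the enone is taken to bind the catalyst at oxygen with an α-C–H···O contact, which for the (S)-prolinol-derived catalyst exposes the face leading to 4R; the (R)-prolinol-derived catalyst is therefore specified for 4S, and its antipode would be substituted, with no other change, if a configurational correlation showed the opposite sense.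
Remark (order in ring B): the isobutyryl group is placed before the prenyl groups, so that only one ring-B carbon is unsubstituted when alkylation begins.
Remark (reagent): amide 15 is taken as a purchased compound.

**Route**

Step 1
Reactants: 1 phloroglucinol (benzene-1,3,5-triol)
Product: 2 1,3,5-tris(methoxymethoxy)benzene
Conditions: NaH, MOMCl, DMF, 0 °C → rt
Reagents that add atoms: chloromethyl methyl ether, COCCl
Why: Williamson O-alkylation of the three phenoxides with the reactive α-chloro ether should give the tris-acetal, which is base-stable and later directs both ring metalations.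

Step 2
Reactants: 3 methyl vinyl ketone (but-3-en-2-one)
Product: 5 3-bromobut-3-en-2-one, via 3,4-dibromobutan-2-one 4 (not isolated)
Conditions: Br2, CH2Cl2, −10 °C; then Et3N, 0 °C
Reagents that add atoms: bromine, BrBr
Why: bromination–dehydrobromination (bromine addition, then E1cB loss of HBr from the acidic α-position) is the standard entry to α-bromo enones, and the labile product is used at once.

Step 3
Reactants: 2 1,3,5-tris(methoxymethoxy)benzene; 5 3-bromobut-3-en-2-one
Product: 8 3-[2,4,6-tris(methoxymethoxy)phenyl]but-3-en-2-one, via 2-lithio-1,3,5-tris(methoxymethoxy)benzene 6 (not isolated), via arylzinc chloride 7 (not isolated)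
Conditions: n-BuLi, THF, 0 °C; ZnCl2, 0 °C → rt; then 5, Pd2(dba)3 (2 mol%), 2-dicyclohexylphosphino-2',6'-dimethoxybiphenyl (8 mol%), THF, rt
Reagents that add atoms: none
Why: directed ortho-lithiation between two MOM ethers, transmetalation to zinc and Negishi coupling (zerovalent palladium inserts into the vinylic C–Br bond) should attach the aryl group to the enone α-carbon under non-aqueous, base-free conditions that the ketone and the acetals tolerate.

Step 4
Reactants: 8 3-[2,4,6-tris(methoxymethoxy)phenyl]but-3-en-2-one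
Product: 9 2-(triisopropylsilyloxy)-3-[2,4,6-tris(methoxymethoxy)phenyl]buta-1,3-diene
Conditions: TIPSOTf, Et3N, CH2Cl2, 0 °C
Reagents that add atoms: triisopropylsilyl trifluoromethanesulfonate, CC(C)[Si](OS(=O)(=O)C(F)(F)F)(C(C)C)C(C)C
Why: soft enolisation and O-silylation of the methyl ketone, whose methyl group carries the only α-hydrogens, should give the 2-silyloxydiene.

Step 5
Reactants: 9 2-(triisopropylsilyloxy)-3-[2,4,6-tris(methoxymethoxy)phenyl]buta-1,3-diene; 3 methyl vinyl ketone
Product: 10 (4S)-4-acetyl-1-(triisopropylsilyloxy)-2-[2,4,6-tris(methoxymethoxy)phenyl]cyclohex-1-ene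
Conditions: 3 (3 equiv), (R)-3,3-diphenyl-1-(o-tolyl)hexahydropyrrolo[1,2-c][1,3,2]oxazaborole (20 mol%), HN(SO2CF3)2 (17 mol%), CH2Cl2, −78 → −20 °C; Et3N quench
Reagents that add atoms: none
Why: The N-protonated oxazaborolidine is a cationic boron Lewis acid that binds methyl vinyl ketone at oxygen and lowers its LUMO, and the diene then adds in a concerted, asynchronous, suprafacial [4+2] cycloaddition; the closest known reaction type is the oxazaborolidinium-catalysed enantioselective Diels–Alder reaction of 2-triisopropylsilyloxybutadiene with vinyl ketones and acrylates. Ring A is closed in this intermolecular [4+2] mode, the C5–C6 bond (unsubstituted diene terminus beside the silyloxy carbon onto the enone β-carbon) leading and the C3–C4 bond following. C4 is the only new stereocentre and is controlled by the catalyst, which holds the s-trans enone by B–O coordination and an α-C–H···O contact and covers one face with a phenyl group of the prolinol unit, so that the diene should reach the α-carbon from the open face and give 4S. The step needs para regioselectivity (acetyl 1,4 to oxygen) and enantiofacial selectivity: the first is secured by the 2-silyloxy group, whose donor effect dominates because the di-ortho-substituted aryl ring is twisted out of conjugation with the diene, the second by the catalyst. Endo or exo approach is immaterial because a single stereocentre results, and the product keeps C1 as a silyl enol ether, so C2 remains unset.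

Step 6
Reactants: 10 (4S)-4-acetyl-1-(triisopropylsilyloxy)-2-[2,4,6-tris(methoxymethoxy)phenyl]cyclohex-1-ene
Product: 11 (4S)-4-(prop-1-en-2-yl)-1-(triisopropylsilyloxy)-2-[2,4,6-tris(methoxymethoxy)phenyl]cyclohex-1-ene
Conditions: Cp2TiMe2, toluene, 70 °C, dark
Reagents that add atoms: dimethyltitanocene, C[Ti](C)(C1C=CC=C1)C1C=CC=C1
Why: Petasis methylenation (titanocene methylidene, [2+2] addition to the ketone and cycloreversion) converts acetyl into isopropenyl without basic species, so the C4 centre beside the carbonyl is not epimerised and the silyl enol ether and acetals should remain.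

Step 7
Reactants: 11 (4S)-4-(prop-1-en-2-yl)-1-(triisopropylsilyloxy)-2-[2,4,6-tris(methoxymethoxy)phenyl]cyclohex-1-ene
Product: 13 (2R,4S)-4-(prop-1-en-2-yl)-2-[2,4,6-tris(methoxymethoxy)phenyl]cyclohexan-1-one, via trans C2 epimer 12 (not isolated)
Conditions: Bu4NF, AcOH, THF, 0 °C; then K2CO3 (cat.), MeOH, rt
Reagents that add atoms: none
Why: fluoride desilylation of the silyl enol ether releases the C1 ketone, and base-catalysed epimerisation at C2 (thermodynamic control) should funnel the material to the cis-2,4 isomer with aryl and isopropenyl both equatorial, which sets C2 as R from the fixed C4 centre.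

Step 8
Reactants: 13 (2R,4S)-4-(prop-1-en-2-yl)-2-[2,4,6-tris(methoxymethoxy)phenyl]cyclohexan-1-one
Product: 14 (1R,2R,4S)-1-methyl-4-(prop-1-en-2-yl)-2-[2,4,6-tris(methoxymethoxy)phenyl]cyclohexan-1-ol
Conditions: MeMgBr, LaCl3·2LiCl, THF, −78 → 0 °C
Reagents that add atoms: methylmagnesium bromide, C[Mg]Br
Why: Grignard 1,2-addition, with the oxophilic lanthanum salt suppressing enolisation of the α-aryl ketone, should deliver the methyl group along the equatorial trajectory anti to the neighbouring equatorial aryl group, giving equatorial CH3 trans to aryl and axial OH cis to aryl (1R), as is usual for 2-substituted cyclohexanones.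

Step 9
Reactants: 14 (1R,2R,4S)-1-methyl-4-(prop-1-en-2-yl)-2-[2,4,6-tris(methoxymethoxy)phenyl]cyclohexan-1-ol; 15 N-methoxy-N-methylisobutyramide
Product: 17 1-{3-[(1R,2R,5S)-2-hydroxy-2-methyl-5-(prop-1-en-2-yl)cyclohexyl]-2,4,6-tris(methoxymethoxy)phenyl}-2-methylpropan-1-one, via dilithio species 16 (not isolated)
Conditions: n-BuLi (2.4 equiv), THF, 0 °C; then 15, −78 → 0 °C; H2O
Reagents that add atoms: none
Why: directed ortho-metalation: after deprotonation of the hydroxyl group, lithiation should occur at one of the two equivalent ring-B C–H positions flanked by two MOM ethers, and acylation by the N-methoxy-N-methylamide stops at the ketone through its chelated tetrahedral adduct, which the alkoxide does not disturb.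

Step 10
Reactants: 17 1-{3-[(1R,2R,5S)-2-hydroxy-2-methyl-5-(prop-1-en-2-yl)cyclohexyl]-2,4,6-tris(methoxymethoxy)phenyl}-2-methylpropan-1-one
Product: 18 1-{2,4,6-trihydroxy-3-[(1R,2R,5S)-2-hydroxy-2-methyl-5-(prop-1-en-2-yl)cyclohexyl]phenyl}-2-methylpropan-1-one
Conditions: HCl (aq., 3 M), MeOH, 25 °C
Reagents that add atoms: none
Why: acid-catalysed acetal exchange with methanol removes the three aryl MOM groups as dimethoxymethane, and dilute acid at ambient temperature is not expected to ionise the tertiary alcohol or protonate the isopropenyl group.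

Step 11
Reactants: 18 1-{2,4,6-trihydroxy-3-[(1R,2R,5S)-2-hydroxy-2-methyl-5-(prop-1-en-2-yl)cyclohexyl]phenyl}-2-methylpropan-1-one; 19 prenyl bromide (1-bromo-3-methylbut-2-ene)
Product: 21 3,5-dihydroxy-4-[(1R,2R,5S)-2-hydroxy-2-methyl-5-(prop-1-en-2-yl)cyclohexyl]-6,6-bis(3-methylbut-2-en-1-yl)-2-(2-methylpropanoyl)cyclohexa-2,4-dien-1-one (target), via monoprenyl acylphloroglucinol 20 (not isolated)
Conditions: NaOMe, MeOH, 0 °C; 19 (2.2 equiv), 0 °C → rt
Reagents that add atoms: none
Why: base-mediated C-alkylation followed by alkylative dearomatisation: the first prenyl group enters the only unsubstituted ring-B carbon and the second is expected at the same carbon, because the other alkyl-bearing carbon is shielded by the bulky cyclohexyl group, as in the classical conversion of prenylated acylphloroglucinols into lupulone-type trienolones; no stereocentre is formed.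

**Compound list**

1 | phloroglucinol | Oc1cc(O)cc(O)c1 | starting material
2 | 1,3,5-tris(methoxymethoxy)benzene | COCOc1cc(OCOC)cc(OCOC)c1 | intermediate
3 | methyl vinyl ketone | C=CC(C)=O | starting material
4 | 3,4-dibromobutan-2-one (racemic) | CC(=O)C(Br)CBr | intermediate
5 | 3-bromobut-3-en-2-one | C=C(Br)C(C)=O | intermediate
6 | 2-lithio-1,3,5-tris(methoxymethoxy)benzene | [Li]c1c(OCOC)cc(OCOC)cc1OCOC | intermediate
7 | [2,4,6-tris(methoxymethoxy)phenyl]zinc chloride | Cl[Zn]c1c(OCOC)cc(OCOC)cc1OCOC | intermediate
8 | 3-[2,4,6-tris(methoxymethoxy)phenyl]but-3-en-2-one | C=C(C(C)=O)c1c(OCOC)cc(OCOC)cc1OCOC | intermediate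
9 | 2-(triisopropylsilyloxy)-3-[2,4,6-tris(methoxymethoxy)phenyl]buta-1,3-diene | C=C(O[Si](C(C)C)(C(C)C)C(C)C)C(=C)c1c(OCOC)cc(OCOC)cc1OCOC | intermediate
10 | (4S)-4-acetyl-1-(triisopropylsilyloxy)-2-[2,4,6-tris(methoxymethoxy)phenyl]cyclohex-1-ene | CC(=O)[C@H]1CCC(O[Si](C(C)C)(C(C)C)C(C)C)=C(c2c(OCOC)cc(OCOC)cc2OCOC)C1 | intermediate
11 | (4S)-4-(prop-1-en-2-yl)-1-(triisopropylsilyloxy)-2-[2,4,6-tris(methoxymethoxy)phenyl]cyclohex-1-ene | C=C(C)[C@H]1CCC(O[Si](C(C)C)(C(C)C)C(C)C)=C(c2c(OCOC)cc(OCOC)cc2OCOC)C1 | intermediate
12 | (2S,4S)-4-(prop-1-en-2-yl)-2-[2,4,6-tris(methoxymethoxy)phenyl]cyclohexan-1-one (trans) | C=C(C)[C@H]1CCC(=O)[C@H](c2c(OCOC)cc(OCOC)cc2OCOC)C1 | intermediate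
13 | (2R,4S)-4-(prop-1-en-2-yl)-2-[2,4,6-tris(methoxymethoxy)phenyl]cyclohexan-1-one (cis) | C=C(C)[C@H]1CCC(=O)[C@@H](c2c(OCOC)cc(OCOC)cc2OCOC)C1 | intermediate
14 | (1R,2R,4S)-1-methyl-4-(prop-1-en-2-yl)-2-[2,4,6-tris(methoxymethoxy)phenyl]cyclohexan-1-ol | C=C(C)[C@H]1CC[C@@](C)(O)[C@@H](c2c(OCOC)cc(OCOC)cc2OCOC)C1 | intermediate
15 | N-methoxy-N-methylisobutyramide | CC(C)C(=O)N(C)OC | starting material
16 | lithium alkoxide of 14, lithiated at a ring-B C–H between two MOM ethers | C=C(C)[C@H]1CC[C@@](C)(O[Li])[C@@H](c2c(OCOC)cc(OCOC)c([Li])c2OCOC)C1 | intermediate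
17 | 1-{3-[(1R,2R,5S)-2-hydroxy-2-methyl-5-(prop-1-en-2-yl)cyclohexyl]-2,4,6-tris(methoxymethoxy)phenyl}-2-methylpropan-1-one | C=C(C)[C@H]1CC[C@@](C)(O)[C@@H](c2c(OCOC)cc(OCOC)c(C(=O)C(C)C)c2OCOC)C1 | intermediate
18 | 1-{2,4,6-trihydroxy-3-[(1R,2R,5S)-2-hydroxy-2-methyl-5-(prop-1-en-2-yl)cyclohexyl]phenyl}-2-methylpropan-1-one | C=C(C)[C@H]1CC[C@@](C)(O)[C@@H](c2c(O)cc(O)c(C(=O)C(C)C)c2O)C1 | intermediate
19 | prenyl bromide | CC(C)=CCBr | starting material
20 | 1-{2,4,6-trihydroxy-3-[(1R,2R,5S)-2-hydroxy-2-methyl-5-(prop-1-en-2-yl)cyclohexyl]-5-(3-methylbut-2-en-1-yl)phenyl}-2-methylpropan-1-one | C=C(C)[C@H]1CC[C@@](C)(O)[C@@H](c2c(O)c(CC=C(C)C)c(O)c(C(=O)C(C)C)c2O)C1 | intermediate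
21 | 3,5-dihydroxy-4-[(1R,2R,5S)-2-hydroxy-2-methyl-5-(prop-1-en-2-yl)cyclohexyl]-6,6-bis(3-methylbut-2-en-1-yl)-2-(2-methylpropanoyl)cyclohexa-2,4-dien-1-one | C=C(C)[C@H]1CC[C@@](C)(O)[C@@H](C2=C(O)C(CC=C(C)C)(CC=C(C)C)C(=O)C(C(=O)C(C)C)=C2O)C1 | target

**Step count and risks**

Total: 11 steps. Longest linear sequence: 10 steps (steps 1 and 3–11).

Steps most likely to fail:

Step 5. The cycloaddition may stall because the six acetal oxygens of the diene sequester the cationic catalyst, the hindered 2,3-disubstituted diene may react slowly enough for adventitious acid to hydrolyse the silyl enol ether, or facial discrimination may be insufficient. Fallback: stereocontrol is moved from the catalyst to a covalently bound auxiliary. Setting out from diene 9, Et2AlCl-promoted Diels–Alder addition to (R)-3-acryloyl-4-benzyloxazolidin-2-one F1 (from (R)-4-benzyloxazolidin-2-one and acryloyl chloride) should give the imide (4R)-4-benzyl-3-{[(1S)-4-(triisopropylsilyloxy)-3-[2,4,6-tris(methoxymethoxy)phenyl]cyclohex-3-en-1-yl]carbonyl}oxazolidin-2-one F2, the diene adding anti to the benzyl group of the chelated s-cis imide. Transamidation with MeNHOMe·HCl and AlMe3 would give the N-methoxy-N-methylamide F3, and MeMgBr addition returns the route to ketone 10.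

Step 11. O-Alkylation, over-alkylation or alkylation at the cyclohexyl-bearing carbon may compete with the desired geminal C-alkylation, since prenyl bromide is a hard, unselective electrophile toward the polyanion. Fallback: from triol 18, Tsuji–Trost double C-allylation with allyl methyl carbonate and Pd(PPh3)4 (a soft π-allyl electrophile that alkylates at carbon) should give the gem-diallyl trienolone 3,5-dihydroxy-4-[(1R,2R,5S)-2-hydroxy-2-methyl-5-(prop-1-en-2-yl)cyclohexyl]-2-(2-methylpropanoyl)-6,6-di(prop-2-en-1-yl)cyclohexa-2,4-dien-1-one F4. Double cross-metathesis with 2-methylbut-2-ene and the second-generation Grubbs catalyst, in which the 1,1-disubstituted isopropenyl group is expected to react much more slowly than the terminal allyl groups, comes back to the route at target 21.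

Step 3. Polymerisation or conjugate-addition loss of the bromoenone may outrun transmetalation from the hindered di-ortho-substituted arylzinc. Fallback: the enone is built without cross-coupling. From arene 2, lithiation as before and copper-catalysed (CuI) opening of racemic propylene oxide at the terminal carbon should give 1-[2,4,6-tris(methoxymethoxy)phenyl]propan-2-ol F5. Dess–Martin oxidation gives 1-[2,4,6-tris(methoxymethoxy)phenyl]propan-2-one F6, and Mannich-type α-methylenation at the benzylic carbon (paraformaldehyde, diisopropylammonium trifluoroacetate, THF, reflux) rejoins the route at enone 8.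

**Further compounds**

F1 | step 5 | (R)-3-acryloyl-4-benzyloxazolidin-2-one | C=CC(=O)N1[C@H](Cc2ccccc2)COC1=O
F2 | step 5 | (4R)-4-benzyl-3-{[(1S)-4-(triisopropylsilyloxy)-3-[2,4,6-tris(methoxymethoxy)phenyl]cyclohex-3-en-1-yl]carbonyl}oxazolidin-2-one | O=C([C@H]1CCC(O[Si](C(C)C)(C(C)C)C(C)C)=C(c2c(OCOC)cc(OCOC)cc2OCOC)C1)N1[C@H](Cc2ccccc2)COC1=O
F3 | step 5 | (1S)-N-methoxy-N-methyl-4-(triisopropylsilyloxy)-3-[2,4,6-tris(methoxymethoxy)phenyl]cyclohex-3-ene-1-carboxamide | CON(C)C(=O)[C@H]1CCC(O[Si](C(C)C)(C(C)C)C(C)C)=C(c2c(OCOC)cc(OCOC)cc2OCOC)C1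
F4 | step 11 | 3,5-dihydroxy-4-[(1R,2R,5S)-2-hydroxy-2-methyl-5-(prop-1-en-2-yl)cyclohexyl]-2-(2-methylpropanoyl)-6,6-di(prop-2-en-1-yl)cyclohexa-2,4-dien-1-one | C=C(C)[C@H]1CC[C@@](C)(O)[C@@H](C2=C(O)C(CC=C)(CC=C)C(=O)C(C(=O)C(C)C)=C2O)C1
F5 | step 3 | 1-[2,4,6-tris(methoxymethoxy)phenyl]propan-2-ol (racemic) | CC(O)Cc1c(OCOC)cc(OCOC)cc1OCOC
F6 | step 3 | 1-[2,4,6-tris(methoxymethoxy)phenyl]propan-2-one | CC(=O)Cc1c(OCOC)cc(OCOC)cc1OCOC
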